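**Retrosynthetic overview**
1. The last C=C bond is C15=C15′ (Wittig), joining a ring A C20 trienal to a ring B C20 phosphonium salt; the C8 ketone is unveiled at the very end by MnO2 oxidation of the C8 carbinol.
2. Each half comes from a Stille coupling of one common (2E,4E)-dienyl stannane (C11–C15 unit) with a ring-bearing (E)-vinyl iodide (C10–I or C10′–I).
3. Ring A is formed first, by ring expansion of a cyclopentane: a silylene-tethered Mukaiyama aldol/semipinacol 1,2-shift makes C7–C8, the C6 carbinol and the C5 ketone (later C5=CH2). The cyclopentane comes from 2,2-dimethylcyclopentanone by asymmetric β-boration (C3) and acyl-anion addition.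
4. Ring B is formed second: Robinson annulation and dehydrogenation to 4,4-dimethylcyclohexadienone, Rh-catalysed asymmetric alkenylation (C6′), α-methylation and dienyl triflate reduction.
5. The C9 and C9′ methyl groups with E geometry come from Zr-catalysed alkyne carboalumination/iodination.

Assumption: carotenoid numbering (C1–C20, primes for the ring B half) is used in the comments; the C8 carbinol centre made in step 8 is carried as an epimer mixture because it ends as the ketone.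

**Route**

Step 1
Reactants: 1 2,2-dimethylcyclopentan-1-one
Product: 2 5,5-dimethylcyclopent-2-en-1-one
Conditions: IBX (2-iodoxybenzoic acid, 1.5 equiv), DMSO/PhMe, 70 °C
Reagents that add atoms: none
Why: IBX α,β-dehydrogenation of a ketone can enolise only toward the CH2 side because the other α-carbon is quaternary, so one enone forms.

Step 2
Reactants: 2 5,5-dimethylcyclopent-2-en-1-one
Product: 4 (S)-3-hydroxy-5,5-dimethylcyclopentan-1-one, via pinacol boronate 3 (not isolated)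
Conditions: CuCl (3 mol%), NaOtBu (6 mol%), (R,Sp)-Josiphos (3.3 mol%), B2(pin)2 (1.1 equiv), MeOH (2 equiv), THF, rt; then NaBO3·4H2O, THF/H2O, rt
Reagents that add atoms: bis(pinacolato)diboron CC1(C)OB(OC1(C)C)B1OC(C)(C)C(C)(C)O1 (boryl group of 3); sodium perborate B(=O)O[O-].[Na+] (hydroxyl oxygen of 4)
Why: Copper-catalysed asymmetric conjugate borylation sets C3 under ligand control (ligand enantiomer chosen to give S, checked as the Mosher ester) and perborate oxidation replaces boron by OH with retention.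

Step 3
Reactants: 4 (S)-3-hydroxy-5,5-dimethylcyclopentan-1-one
Product: 5 (S)-3-(tert-butyldimethylsilyloxy)-5,5-dimethylcyclopentan-1-one
Conditions: t-BuMe2SiCl, imidazole, DMF, rt
Reagents that add atoms: tert-butyldimethylsilyl chloride CC(C)(C)[Si](C)(C)Cl
Why: Standard silylation protects the secondary alcohol and gives the bulky group that steers the next addition.

Step 4
Reactants: 5 (S)-3-(tert-butyldimethylsilyloxy)-5,5-dimethylcyclopentan-1-one; 6 ethyl vinyl ether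
Product: 8 1-[(1S,4S)-4-(tert-butyldimethylsilyloxy)-1-hydroxy-2,2-dimethylcyclopentyl]ethan-1-one, via ethoxyvinyl carbinol 7 (not isolated)
Conditions: 6, t-BuLi, THF, −78 → 0 °C; CeCl3, −78 °C; then 5, −78 °C; 1 M HCl, THF, 0 °C
Reagents that add atoms: water O
Why: 1,2-addition of the 1-ethoxyvinyl organocerium (acetyl anion equivalent, too weakly basic to enolise or eliminate the β-silyloxy ketone) should occur anti to the C3 silyloxy group so the new tertiary OH is cis to it, and enol ether hydrolysis then gives the methyl ketone.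

Step 5
Reactants: 8 1-[(1S,4S)-4-(tert-butyldimethylsilyloxy)-1-hydroxy-2,2-dimethylcyclopentyl]ethan-1-one
Product: 9 tert-butyl{[(5S,8S)-2,2-di-tert-butyl-6,6-dimethyl-4-methylidene-1,3-dioxa-2-silaspiro[4.4]nonan-8-yl]oxy}dimethylsilane
Conditions: t-Bu2Si(OSO2CF3)2 (1.1 equiv), Et3N (3 equiv), CH2Cl2, 0 °C → rt
Reagents that add atoms: di-tert-butylsilyl bis(trifluoromethanesulfonate) CC(C)(C)[Si](OS(=O)(=O)C(F)(F)F)(OS(=O)(=O)C(F)(F)F)C(C)(C)C
Why: Soft enolisation/O-silylation of the methyl ketone and intramolecular silylation of the tertiary OH close a five-membered cyclic silyl enol ether that holds the two oxygens syn, without touching a stereocentre.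

Step 6
Reactants: 10 prop-2-yn-1-ol
Product: 12 (E)-3-iodo-2-methylprop-2-en-1-ol, via alkenylalane 11 (not isolated)
Conditions: AlMe3 (3 equiv), (C5H5)2ZrCl2 (0.25 equiv), CH2Cl2, 0 °C → rt; then I2, THF, −30 → 0 °C
Reagents that add atoms: trimethylaluminium C[Al](C)C; iodine II
Why: Negishi zirconium-catalysed carboalumination adds methyl and aluminium syn across the alkyne with methyl on the internal carbon, and iodinolysis with retention gives the E vinyl iodide.

Step 7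
Reactants: 12 (E)-3-iodo-2-methylprop-2-en-1-ol
Product: 13 (E)-3-iodo-2-methylprop-2-enal
Conditions: MnO2 (15 equiv), CH2Cl2, rt
Reagents that add atoms: none
Why: MnO2 oxidises the allylic alcohol to the enal without disturbing the alkene geometry.

Step 8
Reactants: 9 tert-butyl{[(5S,8S)-2,2-di-tert-butyl-6,6-dimethyl-4-methylidene-1,3-dioxa-2-silaspiro[4.4]nonan-8-yl]oxy}dimethylsilane; 13 (E)-3-iodo-2-methylprop-2-enal
Product: 14 (6R,9S)-2,2-di-tert-butyl-9-(tert-butyldimethylsilyloxy)-4-[(E)-1-iodoprop-1-en-2-yl]-11,11-dimethyl-1,3-dioxa-2-silaspiro[5.5]undecan-7-one (C4 epimers)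
Conditions: Me3SiOSO2CF3 (10 mol%), 2,6-di-tert-butyl-4-methylpyridine (5 mol%), CH2Cl2, −78 → −30 °C
Reagents that add atoms: none
Why: Proposed new method: a silylene-tethered Mukaiyama aldol/semipinacol ring expansion in which the enol-silane carbon (C7) of 9 attacks silyl-activated 13, the resulting five-membered cyclic silyloxocarbenium ion at C6 has both ring bonds of the old carbinol carbon aligned with its empty orbital, the more electron-rich CMe2 bond migrates (1,2-alkyl shift, five- to six-membered ring) so that the silicon bridge places the new C6–O bond on the face of the former carbinol oxygen (cis to C3–OSi, giving 6R), and the silicon then passes from the new C5 carbonyl oxygen to the C8 silyl ether oxygen, closing the six-membered silylene and returning Me3SiOSO2CF3; the closest known reactions are Mukaiyama aldol–Prins cascades (oxocarbenium interception), Prins–pinacol and oxonium-triggered pinacol ring expansions of 1-(1-alkoxyvinyl)cycloalkanols, and the Lewis-acid α-ketol ring expansion.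

Step 9
Reactants: 14 (6R,9S)-2,2-di-tert-butyl-9-(tert-butyldimethylsilyloxy)-4-[(E)-1-iodoprop-1-en-2-yl]-11,11-dimethyl-1,3-dioxa-2-silaspiro[5.5]undecan-7-one
Product: 15 tert-butyl{[(6R,9S)-2,2-di-tert-butyl-4-[(E)-1-iodoprop-1-en-2-yl]-11,11-dimethyl-7-methylidene-1,3-dioxa-2-silaspiro[5.5]undecan-9-yl]oxy}dimethylsilane
Conditions: Ph3PCH3Br, KOtBu, THF, 0 °C → rt
Reagents that add atoms: methyltriphenylphosphonium bromide C[P+](c1ccccc1)(c1ccccc1)c1ccccc1.[Br-]
Why: Wittig methylenation turns the C5 ketone into the exocyclic methylene; C6 is quaternary and cannot epimerise, and low temperature limits β-elimination of the C3 silyloxy group.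

Step 10
Reactants: 16 (E)-3-methylpent-2-en-4-yn-1-ol
Product: 17 (2E,4E)-3-methyl-5-(tributylstannyl)penta-2,4-dien-1-ol
Conditions: Bu3SnH (1.1 equiv), PdCl2(PPh3)2 (2 mol%), THF, 0 °C
Reagents that add atoms: tributyltin hydride CCCC[SnH](CCCC)CCCC
Why: Palladium-catalysed syn hydrostannation of the terminal alkyne gives the terminal E stannane (the minor internal regioisomer is removed by chromatography).

Step 11
Reactants: 15 tert-butyl{[(6R,9S)-2,2-di-tert-butyl-4-[(E)-1-iodoprop-1-en-2-yl]-11,11-dimethyl-7-methylidene-1,3-dioxa-2-silaspiro[5.5]undecan-9-yl]oxy}dimethylsilane; 17 (2E,4E)-3-methyl-5-(tributylstannyl)penta-2,4-dien-1-ol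
Product: 18 (2E,4E,6E)-7-[(6R,9S)-2,2-di-tert-butyl-9-(tert-butyldimethylsilyloxy)-11,11-dimethyl-7-methylidene-1,3-dioxa-2-silaspiro[5.5]undecan-4-yl]-3-methylocta-2,4,6-trien-1-ol
Conditions: Pd2(dba)3 (2.5 mol%), AsPh3 (20 mol%), NMP, rt → 40 °C, dark
Reagents that add atoms: none
Why: Stille coupling of a vinyl iodide with a dienyl stannane forms C10–C11 with retention of both alkene geometries under neutral conditions.

Step 12
Reactants: 18 (2E,4E,6E)-7-[(6R,9S)-2,2-di-tert-butyl-9-(tert-butyldimethylsilyloxy)-11,11-dimethyl-7-methylidene-1,3-dioxa-2-silaspiro[5.5]undecan-4-yl]-3-methylocta-2,4,6-trien-1-ol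
Product: 19 (2E,4E,6E)-7-[(6R,9S)-2,2-di-tert-butyl-9-(tert-butyldimethylsilyloxy)-11,11-dimethyl-7-methylidene-1,3-dioxa-2-silaspiro[5.5]undecan-4-yl]-3-methylocta-2,4,6-trienal
Conditions: MnO2 (20 equiv), CH2Cl2, rt, dark
Reagents that add atoms: none
Why: MnO2 oxidises only the free allylic C15 alcohol because the C8 and C6 oxygens are tied up in the silylene.

Step 13
Reactants: 20 2-methylpropanal; 21 but-3-en-2-one
Product: 23 4,4-dimethylcyclohex-2-en-1-one, via keto aldehyde 22 (not isolated)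
Conditions: H2SO4 (cat.), 45 °C; then PhMe, reflux (Dean–Stark)
Reagents that add atoms: none
Why: Acid-catalysed Robinson annulation (Michael addition of the aldehyde enol to the enone, then aldol condensation) builds the six-membered ring that becomes ring B.

Step 14
Reactants: 23 4,4-dimethylcyclohex-2-en-1-one
Product: 24 4,4-dimethylcyclohexa-2,5-dien-1-one
Conditions: DDQ (1.3 equiv), TsOH (cat.), dioxane, 100 °C
Reagents that add atoms: none
Why: DDQ dehydrogenation of the enone gives the cross-conjugated dienone, which cannot aromatise because C4 is quaternary.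

Step 15
Reactants: 25 (E)-1,2-dichloroethene; 26 ethynyltrimethylsilane
Product: 27 [(E)-4-chlorobut-3-en-1-yn-1-yl]trimethylsilane
Conditions: 25 (5 equiv), Pd(PPh3)4 (5 mol%), CuI (10 mol%), BuNH2 (2 equiv), Et2O, rt
Reagents that add atoms: none
Why: Sonogashira mono-coupling of the excess dichloroalkene proceeds with retention of the E geometry.

Step 16
Reactants: 27 [(E)-4-chlorobut-3-en-1-yn-1-yl]trimethylsilane
Product: 28 trimethyl[(E)-4-(4,4,5,5-tetramethyl-1,3,2-dioxaborolan-2-yl)but-3-en-1-yn-1-yl]silane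
Conditions: B2(pin)2 (1.2 equiv), Pd2(dba)3 (2 mol%), XPhos (8 mol%), KOAc (3 equiv), dioxane, 90 °C
Reagents that add atoms: bis(pinacolato)diboron CC1(C)OB(OC1(C)C)B1OC(C)(C)C(C)(C)O1
Why: Miyaura borylation of the activated alkenyl chloride gives the E alkenyl boronate with retention.

Step 17
Reactants: 24 4,4-dimethylcyclohexa-2,5-dien-1-one; 28 trimethyl[(E)-4-(4,4,5,5-tetramethyl-1,3,2-dioxaborolan-2-yl)but-3-en-1-yn-1-yl]silane
Product: 29 (R)-4,4-dimethyl-5-[(E)-4-(trimethylsilyl)but-1-en-3-yn-1-yl]cyclohex-2-en-1-one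
Conditions: [Rh(OH)((R)-BINAP)]2 (3 mol%), dioxane/H2O (10:1), 50 °C
Reagents that add atoms: none
Why: Hayashi–Miyaura rhodium-catalysed asymmetric 1,4-addition of the alkenyl boronate to one of the two enantiotopic enone faces of the dienone sets C6′, with the facial sense assigned by the established BINAP model and the base-free medium sparing the silyl alkyne.

Step 18
Reactants: 29 (R)-4,4-dimethyl-5-[(E)-4-(trimethylsilyl)but-1-en-3-yn-1-yl]cyclohex-2-en-1-one
Product: 31 (5S,6S)-4,4,6-trimethyl-5-[(E)-4-(trimethylsilyl)but-1-en-3-yn-1-yl]cyclohex-2-en-1-one, via lithium dienolate 30 (not isolated)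
Conditions: LiN(i-Pr)2 (1.05 equiv), THF, −78 °C; MeI (3 equiv), −78 → −20 °C
Reagents that add atoms: iodomethane CI
Why: Kinetic α′-enolate alkylation is regiospecific (the γ-carbon is quaternary) and puts the methyl trans to the alkenyl group, a centre that is erased in the next step.

Step 19
Reactants: 31 (5S,6S)-4,4,6-trimethyl-5-[(E)-4-(trimethylsilyl)but-1-en-3-yn-1-yl]cyclohex-2-en-1-one
Product: 33 (R)-2,4,4-trimethyl-3-[(E)-4-(trimethylsilyl)but-1-en-3-yn-1-yl]cyclohexa-1,5-dien-1-yl trifluoromethanesulfonate, via potassium dienolate 32 (not isolated)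
Conditions: KN(SiMe3)2 (1.2 equiv), THF, −78 → −40 °C; PhN(SO2CF3)2, −78 °C → rt
Reagents that add atoms: N-phenylbis(trifluoromethanesulfonimide) FC(F)(F)S(=O)(=O)N(c1ccccc1)S(=O)(=O)C(F)(F)F
Why: Deprotonation of the only remaining α-hydrogen and O-triflation give the cross-conjugated dienyl triflate, and the C6′ hydrogen is not acidic so that centre is untouched.

Step 20
Reactants: 33 (R)-2,4,4-trimethyl-3-[(E)-4-(trimethylsilyl)but-1-en-3-yn-1-yl]cyclohexa-1,5-dien-1-yl trifluoromethanesulfonate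
Product: 34 trimethyl{(E)-4-[(1S)-2,6,6-trimethylcyclohexa-2,4-dien-1-yl]but-3-en-1-yn-1-yl}silane
Conditions: Pd(OAc)2 (5 mol%), PPh3 (10 mol%), HCO2H (2 equiv), Bu3N (3 equiv), DMF, 60 °C
Reagents that add atoms: none
Why: Palladium-catalysed formate reduction of the enol triflate replaces OTf by H and leaves the ring B 2,4-diene in place without moving double bonds.

Step 21
Reactants: 34 trimethyl{(E)-4-[(1S)-2,6,6-trimethylcyclohexa-2,4-dien-1-yl]but-3-en-1-yn-1-yl}silane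
Product: 35 (6S)-6-[(E)-but-1-en-3-yn-1-yl]-1,5,5-trimethylcyclohexa-1,3-diene
Conditions: K2CO3 (0.2 equiv), MeOH/THF, 0 °C → rt
Reagents that add atoms: none
Why: Mild methanolysis of the alkynyl silane frees the terminal alkyne under conditions too weakly basic to touch the C6′ hydrogen.

Step 22
Reactants: 35 (6S)-6-[(E)-but-1-en-3-yn-1-yl]-1,5,5-trimethylcyclohexa-1,3-diene
Product: 37 (6S)-6-[(1E,3E)-4-iodo-3-methylbuta-1,3-dien-1-yl]-1,5,5-trimethylcyclohexa-1,3-diene, via alkenylalane 36 (not isolated)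
Conditions: AlMe3 (2.5 equiv), (C5H5)2ZrCl2 (0.25 equiv), ClCH2CH2Cl, 0 °C → rt; then I2 (1.2 equiv), THF, −30 °C
Reagents that add atoms: trimethylaluminium C[Al](C)C; iodine II
Why: Negishi carboalumination of the conjugated enyne installs the C9′ methyl syn to aluminium and iodinolysis gives the E iodide, the alkyne reacting far faster than the ring alkenes.

Step 23
Reactants: 37 (6S)-6-[(1E,3E)-4-iodo-3-methylbuta-1,3-dien-1-yl]-1,5,5-trimethylcyclohexa-1,3-diene; 17 (2E,4E)-3-methyl-5-(tributylstannyl)penta-2,4-dien-1-ol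
Product: 38 (2E,4E,6E,8E)-3,7-dimethyl-9-[(1S)-2,6,6-trimethylcyclohexa-2,4-dien-1-yl]nona-2,4,6,8-tetraen-1-ol
Conditions: Pd2(dba)3 (2.5 mol%), AsPh3 (20 mol%), NMP, rt → 40 °C, dark
Reagents that add atoms: none
Why: Stille coupling forms C10′–C11′ with retention of geometry under neutral conditions that leave C6′ alone.

Step 24
Reactants: 38 (2E,4E,6E,8E)-3,7-dimethyl-9-[(1S)-2,6,6-trimethylcyclohexa-2,4-dien-1-yl]nona-2,4,6,8-tetraen-1-ol
Product: 39 {(2E,4E,6E,8E)-3,7-dimethyl-9-[(1S)-2,6,6-trimethylcyclohexa-2,4-dien-1-yl]nona-2,4,6,8-tetraen-1-yl}triphenylphosphonium bromide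
Conditions: PPh3·HBr (1.05 equiv), MeOH, 0 °C → rt, dark
Reagents that add atoms: triphenylphosphine hydrobromide [Br-].c1ccc(cc1)[PH+](c1ccccc1)c1ccccc1
Why: Direct phosphonium salt formation from a polyenyl allylic alcohol, as practised on retinol, goes through the delocalised cation trapped at the terminal carbon by PPh3.

Step 25
Reactants: 19 (2E,4E,6E)-7-[(6R,9S)-2,2-di-tert-butyl-9-(tert-butyldimethylsilyloxy)-11,11-dimethyl-7-methylidene-1,3-dioxa-2-silaspiro[5.5]undecan-4-yl]-3-methylocta-2,4,6-trienal; 39 {(2E,4E,6E,8E)-3,7-dimethyl-9-[(1S)-2,6,6-trimethylcyclohexa-2,4-dien-1-yl]nona-2,4,6,8-tetraen-1-yl}triphenylphosphonium bromide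
Product: 42 all-E C40 polyene carrying the 3-O-tert-butyldimethylsilyl ether and the 6,8-O-di-tert-butylsilylene (3S,6R,6′S), via ylide 40 (not isolated), via 15Z isomer 41 (not isolated)
Conditions: NaOMe (1.1 equiv), MeOH/CH2Cl2, −10 °C → rt, dark; then heptane, 70 °C, 2 h
Reagents that add atoms: none
Why: Wittig olefination forms C15=C15′, and the central cis isomer, the least stable geometry in carotenoids, is equilibrated thermally to all-E at a temperature below that needed for hydrogen shifts in ring B.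

Step 26
Reactants: 42 all-E C40 polyene carrying the 3-O-tert-butyldimethylsilyl ether and the 6,8-O-di-tert-butylsilylene
Product: 43 (3E,5E,7E,9E,11E,13E,15E,17E)-1-[(1R,4S)-1,4-dihydroxy-2,2-dimethyl-6-methylidenecyclohexyl]-3,7,12,16-tetramethyl-18-[(1S)-2,6,6-trimethylcyclohexa-2,4-dien-1-yl]octadeca-3,5,7,9,11,13,15,17-octaen-2-ol (C2 epimers)
Conditions: Bu4NF (4 equiv), THF, 0 °C → rt, dark
Reagents that add atoms: none
Why: Fluoride cleaves the cyclic silylene and the secondary silyl ether in one operation without affecting the polyene or any stereocentre.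

Step 27
Reactants: 43 (3E,5E,7E,9E,11E,13E,15E,17E)-1-[(1R,4S)-1,4-dihydroxy-2,2-dimethyl-6-methylidenecyclohexyl]-3,7,12,16-tetramethyl-18-[(1S)-2,6,6-trimethylcyclohexa-2,4-dien-1-yl]octadeca-3,5,7,9,11,13,15,17-octaen-2-ol
Product: 44 (3E,5E,7E,9E,11E,13E,15E,17E)-1-[(1R,4S)-1,4-dihydroxy-2,2-dimethyl-6-methylidenecyclohexyl]-3,7,12,16-tetramethyl-18-[(1S)-2,6,6-trimethylcyclohexa-2,4-dien-1-yl]octadeca-3,5,7,9,11,13,15,17-octaen-2-one (CNP0261423.1)
Conditions: MnO2 (20 equiv), CH2Cl2, rt, dark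
Reagents that add atoms: none
Why: MnO2 oxidises only the polyene-conjugated allylic C8 alcohol, leaving the saturated C3 and tertiary C6 alcohols, and converges both C8 epimers on the ketone.

**Compound list**
1 | 2,2-dimethylcyclopentan-1-one | O=C1CCCC1(C)C | starting material
2 | 5,5-dimethylcyclopent-2-en-1-one | O=C1C=CCC1(C)C | intermediate
3 | (S)-5,5-dimethyl-3-(4,4,5,5-tetramethyl-1,3,2-dioxaborolan-2-yl)cyclopentan-1-one | O=C1C[C@@H](B2OC(C)(C)C(C)(C)O2)CC1(C)C | intermediate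
4 | (S)-3-hydroxy-5,5-dimethylcyclopentan-1-one | O=C1C[C@@H](O)CC1(C)C | intermediate
5 | (S)-3-(tert-butyldimethylsilyloxy)-5,5-dimethylcyclopentan-1-one | O=C1C[C@@H](O[Si](C)(C)C(C)(C)C)CC1(C)C | intermediate
6 | ethyl vinyl ether | C=COCC | starting material
7 | (1S,4S)-4-(tert-butyldimethylsilyloxy)-1-(1-ethoxyethenyl)-2,2-dimethylcyclopentan-1-ol | C=C(OCC)[C@]1(O)C[C@@H](O[Si](C)(C)C(C)(C)C)CC1(C)C | intermediate
8 | 1-[(1S,4S)-4-(tert-butyldimethylsilyloxy)-1-hydroxy-2,2-dimethylcyclopentyl]ethan-1-one | CC(=O)[C@]1(O)C[C@@H](O[Si](C)(C)C(C)(C)C)CC1(C)C | intermediate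
9 | tert-butyl{[(5S,8S)-2,2-di-tert-butyl-6,6-dimethyl-4-methylidene-1,3-dioxa-2-silaspiro[4.4]nonan-8-yl]oxy}dimethylsilane | C=C1O[Si](C(C)(C)C)(C(C)(C)C)O[C@]12C[C@@H](O[Si](C)(C)C(C)(C)C)CC2(C)C | intermediate
10 | prop-2-yn-1-ol | C#CCO | starting material
11 | dimethyl{[(E)-3-(dimethylalumanyl)-2-methylprop-2-en-1-yl]oxy}alumane | C[Al](C)/C=C(C)/CO[Al](C)C | intermediate
12 | (E)-3-iodo-2-methylprop-2-en-1-ol | OC/C(C)=C/I | intermediate
13 | (E)-3-iodo-2-methylprop-2-enal | O=C/C(C)=C/I | intermediate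
14 | (6R,9S)-2,2-di-tert-butyl-9-(tert-butyldimethylsilyloxy)-4-[(E)-1-iodoprop-1-en-2-yl]-11,11-dimethyl-1,3-dioxa-2-silaspiro[5.5]undecan-7-one (C4 epimers) | O=C1C[C@@H](O[Si](C)(C)C(C)(C)C)CC(C)(C)[C@]12CC(/C(C)=C/I)O[Si](C(C)(C)C)(C(C)(C)C)O2 | intermediate
15 | tert-butyl{[(6R,9S)-2,2-di-tert-butyl-4-[(E)-1-iodoprop-1-en-2-yl]-11,11-dimethyl-7-methylidene-1,3-dioxa-2-silaspiro[5.5]undecan-9-yl]oxy}dimethylsilane (C4 epimers) | C=C1C[C@@H](O[Si](C)(C)C(C)(C)C)CC(C)(C)[C@]12CC(/C(C)=C/I)O[Si](C(C)(C)C)(C(C)(C)C)O2 | intermediate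
16 | (E)-3-methylpent-2-en-4-yn-1-ol | OC/C=C(C)/C#C | starting material
17 | (2E,4E)-3-methyl-5-(tributylstannyl)penta-2,4-dien-1-ol | OC/C=C(C)/C=C/[Sn](CCCC)(CCCC)CCCC | intermediate
18 | (2E,4E,6E)-7-[(6R,9S)-2,2-di-tert-butyl-9-(tert-butyldimethylsilyloxy)-11,11-dimethyl-7-methylidene-1,3-dioxa-2-silaspiro[5.5]undecan-4-yl]-3-methylocta-2,4,6-trien-1-ol | C=C1C[C@@H](O[Si](C)(C)C(C)(C)C)CC(C)(C)[C@]12CC(/C(C)=C/C=C/C(C)=C/CO)O[Si](C(C)(C)C)(C(C)(C)C)O2 | intermediate
19 | (2E,4E,6E)-7-[(6R,9S)-2,2-di-tert-butyl-9-(tert-butyldimethylsilyloxy)-11,11-dimethyl-7-methylidene-1,3-dioxa-2-silaspiro[5.5]undecan-4-yl]-3-methylocta-2,4,6-trienal | C=C1C[C@@H](O[Si](C)(C)C(C)(C)C)CC(C)(C)[C@]12CC(/C(C)=C/C=C/C(C)=C/C=O)O[Si](C(C)(C)C)(C(C)(C)C)O2 | intermediate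
20 | 2-methylpropanal | CC(C)C=O | starting material
21 | but-3-en-2-one | CC(=O)C=C | starting material
22 | 2,2-dimethyl-5-oxohexanal | CC(=O)CCC(C)(C)C=O | intermediate
23 | 4,4-dimethylcyclohex-2-en-1-one | O=C1C=CC(C)(C)CC1 | intermediate
24 | 4,4-dimethylcyclohexa-2,5-dien-1-one | O=C1C=CC(C)(C)C=C1 | intermediate
25 | (E)-1,2-dichloroethene | Cl/C=C/Cl | starting material
26 | ethynyltrimethylsilane | C#C[Si](C)(C)C | starting material
27 | [(E)-4-chlorobut-3-en-1-yn-1-yl]trimethylsilane | C[Si](C)(C)C#C/C=C/Cl | intermediate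
28 | trimethyl[(E)-4-(4,4,5,5-tetramethyl-1,3,2-dioxaborolan-2-yl)but-3-en-1-yn-1-yl]silane | C[Si](C)(C)C#C/C=C/B1OC(C)(C)C(C)(C)O1 | intermediate
29 | (R)-4,4-dimethyl-5-[(E)-4-(trimethylsilyl)but-1-en-3-yn-1-yl]cyclohex-2-en-1-one | O=C1C=CC(C)(C)[C@@H](/C=C/C#C[Si](C)(C)C)C1 | intermediate
30 | lithium dienolate of 29 | [Li]OC1=C[C@H](/C=C/C#C[Si](C)(C)C)C(C)(C)C=C1 | intermediate
31 | (5S,6S)-4,4,6-trimethyl-5-[(E)-4-(trimethylsilyl)but-1-en-3-yn-1-yl]cyclohex-2-en-1-one | O=C1C=CC(C)(C)[C@@H](/C=C/C#C[Si](C)(C)C)[C@@H]1C | intermediate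
32 | potassium dienolate of 31 | [K]OC1=C(C)[C@H](/C=C/C#C[Si](C)(C)C)C(C)(C)C=C1 | intermediate
33 | (R)-2,4,4-trimethyl-3-[(E)-4-(trimethylsilyl)but-1-en-3-yn-1-yl]cyclohexa-1,5-dien-1-yl trifluoromethanesulfonate | CC1=C(OS(=O)(=O)C(F)(F)F)C=CC(C)(C)[C@H]1/C=C/C#C[Si](C)(C)C | intermediate
34 | trimethyl{(E)-4-[(1S)-2,6,6-trimethylcyclohexa-2,4-dien-1-yl]but-3-en-1-yn-1-yl}silane | CC1=CC=CC(C)(C)[C@H]1/C=C/C#C[Si](C)(C)C | intermediate
35 | (6S)-6-[(E)-but-1-en-3-yn-1-yl]-1,5,5-trimethylcyclohexa-1,3-diene | CC1=CC=CC(C)(C)[C@H]1/C=C/C#C | intermediate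
36 | dimethyl{(1E,3E)-2-methyl-4-[(1S)-2,6,6-trimethylcyclohexa-2,4-dien-1-yl]buta-1,3-dien-1-yl}alumane | CC1=CC=CC(C)(C)[C@H]1/C=C/C(C)=C/[Al](C)C | intermediate
37 | (6S)-6-[(1E,3E)-4-iodo-3-methylbuta-1,3-dien-1-yl]-1,5,5-trimethylcyclohexa-1,3-diene | CC1=CC=CC(C)(C)[C@H]1/C=C/C(C)=C/I | intermediate
38 | (2E,4E,6E,8E)-3,7-dimethyl-9-[(1S)-2,6,6-trimethylcyclohexa-2,4-dien-1-yl]nona-2,4,6,8-tetraen-1-ol | CC1=CC=CC(C)(C)[C@H]1/C=C/C(C)=C/C=C/C(C)=C/CO | intermediate
39 | {(2E,4E,6E,8E)-3,7-dimethyl-9-[(1S)-2,6,6-trimethylcyclohexa-2,4-dien-1-yl]nona-2,4,6,8-tetraen-1-yl}triphenylphosphonium bromide | CC1=CC=CC(C)(C)[C@H]1/C=C/C(C)=C/C=C/C(C)=C/C[P+](c2ccccc2)(c3ccccc3)c4ccccc4.[Br-] | intermediate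
40 | phosphorus ylide of 39 | CC1=CC=CC(C)(C)[C@H]1/C=C/C(C)=C/C=C/C(C)=C/C=P(c2ccccc2)(c3ccccc3)c4ccccc4 | intermediate
41 | 15Z isomer of 42 | C=C1C[C@@H](O[Si](C)(C)C(C)(C)C)CC(C)(C)[C@]12CC(/C(C)=C/C=C/C(C)=C/C=C\C=C(C)\C=C\C=C(C)\C=C\[C@H]3C(C)=CC=CC3(C)C)O[Si](C(C)(C)C)(C(C)(C)C)O2 | intermediate
42 | all-E C40 polyene with 3-O-tert-butyldimethylsilyl ether and 6,8-O-di-tert-butylsilylene (3S,6R,6′S; C8 epimers) | C=C1C[C@@H](O[Si](C)(C)C(C)(C)C)CC(C)(C)[C@]12CC(/C(C)=C/C=C/C(C)=C/C=C/C=C(C)/C=C/C=C(C)/C=C/[C@H]3C(C)=CC=CC3(C)C)O[Si](C(C)(C)C)(C(C)(C)C)O2 | intermediate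
43 | (3E,5E,7E,9E,11E,13E,15E,17E)-1-[(1R,4S)-1,4-dihydroxy-2,2-dimethyl-6-methylidenecyclohexyl]-3,7,12,16-tetramethyl-18-[(1S)-2,6,6-trimethylcyclohexa-2,4-dien-1-yl]octadeca-3,5,7,9,11,13,15,17-octaen-2-ol (C2 epimers) | C=C1C[C@@H](O)CC(C)(C)[C@]1(O)CC(O)/C(C)=C/C=C/C(C)=C/C=C/C=C(C)/C=C/C=C(C)/C=C/[C@H]2C(C)=CC=CC2(C)C | intermediate
44 | (3E,5E,7E,9E,11E,13E,15E,17E)-1-[(1R,4S)-1,4-dihydroxy-2,2-dimethyl-6-methylidenecyclohexyl]-3,7,12,16-tetramethyl-18-[(1S)-2,6,6-trimethylcyclohexa-2,4-dien-1-yl]octadeca-3,5,7,9,11,13,15,17-octaen-2-one (CNP0261423.1) | C=C1C[C@@H](O)CC(C)(C)[C@]1(O)CC(=O)/C(C)=C/C=C/C(C)=C/C=C/C=C(C)/C=C/C=C(C)/C=C/[C@H]1C(C)=CC=CC1(C)C | target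

**Totals**
Total step count: 27.
Longest linear sequence: 13 steps (20 and 21 to 44 through steps 13, 14 and 17–27; equally 25 and 26 to 44 through steps 15–27).

**Three steps most likely to fail**

Step 8 (the proposed new step). The silicon may pass to the aldolate oxygen before the 1,2-shift, or the CH2 bond may migrate instead of the CMe2 bond. The fallback uses known reactions, sets out from 8 and comes back at 14. Compound 8 is silylated with Me3SiOSO2CF3 and Et3N to (1S,4S)-4-(tert-butyldimethylsilyloxy)-2,2-dimethyl-1-(trimethylsilyloxy)-1-[1-(trimethylsilyloxy)ethenyl]cyclopentane F7. A conventional Mukaiyama aldol of F7 with 13 (BF3·OEt2, CH2Cl2, −78 °C, citric acid work-up) gives the acyclic aldol 1-[(1S,4S)-4-(tert-butyldimethylsilyloxy)-1-hydroxy-2,2-dimethylcyclopentyl]-3-hydroxy-5-iodo-4-methylpent-4-en-1-one F8. A classical Lewis-acid α-ketol ring expansion (Me2AlCl, CH2Cl2, −20 °C → rt, aluminium-chelated syn transition state) then gives (2R,5S)-5-(tert-butyldimethylsilyloxy)-2-hydroxy-2-[(E)-2-hydroxy-4-iodo-3-methylbut-3-en-1-yl]-3,3-dimethylcyclohexan-1-one F9, and t-Bu2Si(OSO2CF3)2 with 2,6-lutidine closes the silylene to 14.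

Step 4. Attack anti to the C3 silyloxy group on a 3-substituted cyclopentanone may be only moderately selective. The fallback replaces steric control by alkoxide-directed addition followed by Mitsunobu inversion; it sets out from 2 and comes back at 8. Step 2 is run with the enantiomeric Josiphos ligand to give (R)-5,5-dimethyl-3-(4,4,5,5-tetramethyl-1,3,2-dioxaborolan-2-yl)cyclopentan-1-one F1 and, after perborate oxidation, (R)-3-hydroxy-5,5-dimethylcyclopentan-1-one F2. Excess 1-ethoxyvinyllithium is added to unprotected F2 so that the lithium alkoxide delivers the nucleophile syn, giving (1S,3R)-1-(1-ethoxyethenyl)-5,5-dimethylcyclopentane-1,3-diol F3. Dilute HCl hydrolyses F3 to the trans diol 1-[(1S,4R)-1,4-dihydroxy-2,2-dimethylcyclopentyl]ethan-1-one F4. Mitsunobu inversion of the secondary alcohol (4-nitrobenzoic acid, PPh3, DIAD) gives (1S,3S)-3-acetyl-3-hydroxy-4,4-dimethylcyclopentyl 4-nitrobenzoate F5, methanolysis (K2CO3, MeOH) gives the cis diol 1-[(1S,4S)-1,4-dihydroxy-2,2-dimethylcyclopentyl]ethan-1-one F6, and selective silylation of the secondary hydroxyl (t-BuMe2SiCl, imidazole) gives 8.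

Step 17. The β-carbon of 24 is neopentyl and rhodium alkenylation may be slow or poorly selective. The fallback builds the same ring by an asymmetric Robinson-type sequence; it sets out from 27, 21 and 20 and comes back at 29. Heck coupling of 27 with 21 (Pd2(dba)3, P(t-Bu)3, Cy2NMe, dioxane, 80 °C) gives (3E,5E)-8-(trimethylsilyl)octa-3,5-dien-7-yn-2-one F10. Enamine-mediated 1,4-addition of 20 to F10 with a chiral primary amine–thiourea catalyst gives (R)-2,2-dimethyl-5-oxo-3-[(E)-4-(trimethylsilyl)but-1-en-3-yn-1-yl]hexanal F11. Intramolecular aldol condensation of F11 (pyrrolidinium acetate, PhMe, reflux) then gives 29.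

**Further compounds**
F1 | step 4 | (R)-5,5-dimethyl-3-(4,4,5,5-tetramethyl-1,3,2-dioxaborolan-2-yl)cyclopentan-1-one | O=C1C[C@H](B2OC(C)(C)C(C)(C)O2)CC1(C)C
F2 | step 4 | (R)-3-hydroxy-5,5-dimethylcyclopentan-1-one | O=C1C[C@H](O)CC1(C)C
F3 | step 4 | (1S,3R)-1-(1-ethoxyethenyl)-5,5-dimethylcyclopentane-1,3-diol | C=C(OCC)[C@]1(O)C[C@H](O)CC1(C)C
F4 | step 4 | 1-[(1S,4R)-1,4-dihydroxy-2,2-dimethylcyclopentyl]ethan-1-one | CC(=O)[C@]1(O)C[C@H](O)CC1(C)C
F5 | step 4 | (1S,3S)-3-acetyl-3-hydroxy-4,4-dimethylcyclopentyl 4-nitrobenzoate | CC(=O)[C@]1(O)C[C@@H](OC(=O)c2ccc(cc2)[N+](=O)[O-])CC1(C)C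
F6 | step 4 | 1-[(1S,4S)-1,4-dihydroxy-2,2-dimethylcyclopentyl]ethan-1-one | CC(=O)[C@]1(O)C[C@@H](O)CC1(C)C
F7 | step 8 | (1S,4S)-4-(tert-butyldimethylsilyloxy)-2,2-dimethyl-1-(trimethylsilyloxy)-1-[1-(trimethylsilyloxy)ethenyl]cyclopentane | C=C(O[Si](C)(C)C)[C@]1(O[Si](C)(C)C)C[C@@H](O[Si](C)(C)C(C)(C)C)CC1(C)C
F8 | step 8 | 1-[(1S,4S)-4-(tert-butyldimethylsilyloxy)-1-hydroxy-2,2-dimethylcyclopentyl]-3-hydroxy-5-iodo-4-methylpent-4-en-1-one (E; C3 epimers) | O=C(CC(O)/C(C)=C/I)[C@]1(O)C[C@@H](O[Si](C)(C)C(C)(C)C)CC1(C)C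
F9 | step 8 | (2R,5S)-5-(tert-butyldimethylsilyloxy)-2-hydroxy-2-[(E)-2-hydroxy-4-iodo-3-methylbut-3-en-1-yl]-3,3-dimethylcyclohexan-1-one | O=C1C[C@@H](O[Si](C)(C)C(C)(C)C)CC(C)(C)[C@]1(O)CC(O)/C(C)=C/I
F10 | step 17 | (3E,5E)-8-(trimethylsilyl)octa-3,5-dien-7-yn-2-one | CC(=O)/C=C/C=C/C#C[Si](C)(C)C
F11 | step 17 | (R)-2,2-dimethyl-5-oxo-3-[(E)-4-(trimethylsilyl)but-1-en-3-yn-1-yl]hexanal | O=CC(C)(C)[C@@H](/C=C/C#C[Si](C)(C)C)CC(C)=O
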